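I follow G. In the eta flask, D starts as a solid outside the solution, G reacts with it, and L is the catalyst.

in all of them: D 0.95 M

| run | G | L | remark | time |
|---|---|---|---|---|
| eta | 0.665 M | 8 mM | the very flask that is asked about, followed so far |  |
| delta | 0.33 M | 8 mM | run made earlier |  |
| flask | 0.665 M | 8.0 mM |  | 15 min |

| run | time / min | X / % | D / % |
|---|---|---|---|
| eta | 0.500 | 0.3 | 95.1 |
| eta | 1.00 | 3.8 | 90.8 |
| eta | 1.50 | 4.7 | 87.0 |
| eta | 2.00 | 8.7 | 83.4 |
| eta | 2.50 | 11.1 | 80.8 |
| delta | 1.33 | 4.5 | 89.5 |
| delta | 2.50 | 11.7 | 79.5 |
| delta | 4.00 | 21.4 | 70.4 |
| delta | 8.00 | 34.7 | 45.6 |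
| delta | 15.0 | 34.6 | 34.5 |

(standard deviation of a reading: 0.5 percentage points)

- D is a solid; its amount is given per volume of the solution
- at the start none of D is in solution

- teal: doubling the amount of G, all else as stated
- green: doubling the solubility of D, all else as stated
- red: doubling the amount of L, all else as stated
- ochre: doubling the dissolution coefficient of D, all else as stated

- X at 15 min, in percent of the D charged
- the change that raises the amount of X at 15 min, in percent of the D charged most ("none" if none brings more than 2 percentage points) (teal / green / red / ochre / none)
- amount of X at 15 min, in percent of the D charged, after teal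

I keep a ledger for G, which is charged in the smaller amount, so I treat it as the limiting reagent. The first entry is X. In the delta run, X reads 34.7% at 8.00 min and 34.6% at 15.0 min, and G over D there is 34.7%, so I book one G per X. The second entry is G held on the catalyst. At one G per L, it takes at most 1.20% of the eta charge, and I drop it. The books then close at the ceiling, the G charged divided by the D charged, which is the percent of D that can become X at one G each: 70.0% for the eta flask.

Is it reached in time? At 2.50 min, eta and delta differ by 0.6 percentage points, close to the scatter of 0.5 points, though eta holds twice the G. So I borrow the delta pace, 0.0647 /min of the D charged. Reckoned from the last eta reading, that pace meets the ceiling at 11.6 min, earlier than 15 min. I commit to X at the ceiling at 15 min. Green, red and ochre leave G over D unchanged and my reckoned arrival falls before 15 min, so I expect nothing from them. Teal lifts the ceiling to 140%, above the 100% of D charged, and the same pace gives 91.9%. I choose teal.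

The forecast gives 69.8%, teal and 93%, above my teal figure, and says: “The other changes do nothing, because G already limits X.”

The eta flask gives 70.0%, the ceiling of 70.0%. At 15.0 min, 0% of its G is left unbound, and X stands at 70.0% at 150 min. Teal, with its ceiling of 140%, gives 95.2%, a gain of 25 points, and green, red and ochre each gain 0 points. Here Q is dissolved D, and E and Z are forms of L.

    G + E → Z (k = 120 /M/s)
    Q + L → E (k = 1.70 /M/s)
    Z → L + X (k = 1.90 /s)
    D ⇌ Q, rate k4*(cs4 - [Q]) while solid is left; crystals form when [Q] > cs4 (solubility = 0.280 M, k = 0.00560 /s)

A neighbour flask has 0.17 M of G, with the rest as in eta. Its ceiling is 17.9%, and it gives 17.9%.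

The runs are simulated for an exercise.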